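## Analysis of the target

- The target 22 is a flavanone: a 2,3-dihydro-4H-chromen-4-one (rings A and C) that carries a catechol ring B on C2.
- Ring A is pentasubstituted. It has a hydroxyl at C5 that is hydrogen-bonded to the C4 carbonyl, a methoxy group at C7, a 3-methylbut-2-enyl (prenyl) group at C8, and hydrogen only at C6.
- C2 is the only stereocentre and is (S). It is benzylic, bears O1 and lies β to the C4 carbonyl.
- An enolate at C3 can therefore expel O1 (retro-oxa-Michael opening to the chalcone), and a free para-hydroxyl on ring B makes this opening easier. Any basic step after C2 is set is a threat to the configuration.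
- The catechol is prone to oxidation and to chelation of Lewis acids. The prenyl olefin is sensitive to strong protic acid and to electrophilic halogen.
- Two things make the synthesis hard: the regiochemistry on ring A (prenyl at C8 and not C6, methyl on O7 and not O5), and an enantioselective construction of C2 that survives to the end.
- The strategy rests on one feature: O1, C2, C3, C4, C4a and C8a form a 2-aryl-2,3-dihydropyran-4-one whose C2 is the former formyl carbon of protected protocatechualdehyde. If this ring is made first, with C8a already bonded to O1 and to the prenyl-bearing carbon C8, ring A can only grow from C4a and C8, so the prenyl group cannot end up anywhere but C8.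

## Retrosynthetic reasoning

**22 to 21.** The two aryl O–Si bonds are cut last. The free catechol is the group most prone to oxidation, and its para-oxygen is the one that assists opening of ring C, so it is unveiled under buffered, non-basic desilylation once everything else is in place.

**21 to 20.** The O7–CH3 bond is cut. The two phenols of 20 differ strongly: the 5-OH is chelated to C4=O, the 7-OH is free and more acidic. A neutral O-alkylation can therefore place the methyl group on O7 alone, and no differentiated protecting groups are needed on ring A.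

**20 to 18.** Ring A is opened at C7–C8, and the phenol at C5 is written as its keto form. This leaves a β-keto ester side chain on C4a (C5, C6, C7) and the prenyl-bearing methylene C8 on C8a. The cut is made here because C8 is the γ-carbon of an enone that is acylated at C4a. It is activated by both C4=O and C5=O through the C4a=C8a double bond and is far more acidic than C3. The forward step is an intramolecular Claisen condensation followed by enolisation; it has to run from the monoanion so that C3 is never deprotonated.

**18 to 14 and 15.** The C4a–C5 bond is cut, which gives the alkenyl iodide 14 and the acid chloride 15.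
- The three-carbon unit could in principle be attached at C8 first and closed at C4a.
- That order is not used because a strong base removes the C3 proton of 13 kinetically (the α′ position), not the γ proton at C8, and the C3 enolate can expel O1 and destroy C2.
- The unit ends in two carbonyl carbons, so it gives the same ring A whichever of C4a and C8 is bonded first.
- C4a is the only vinylic CH of 13 and can be reached without any enolate through its halide. The acidic methylene of 15 calls for a non-basic organometallic partner.

**14 to 13.** The C4a–I bond is cut. C4a is the nucleophilic α-carbon of the vinylogous ester, so electrophilic halogenation is regiospecific.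

**13 to 9 and 11.** This is the key disconnection. C2–C3 and O1–C8a are cut, which opens ring C to the aldehyde 11 and the diene 9.
- It is made here because it turns the only stereocentre into the carbonyl carbon of an aryl aldehyde, where catalyst-controlled face selection is well established.
- The unsubstituted terminus of 9 becomes C3. The oxygenated carbon that carries the chain becomes C8a, and its chain carbon is C8 with the prenyl group already attached.
- The forward reaction has to join the diene terminus to one face of 11 and then close the ring by addition of the new oxygen to C8a with loss of the enol ether substituent.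

**11 to 10.** The two O–Si bonds are cut. Bulky silyl ethers keep the catechol oxygens from binding the Lewis acid of step 6 and are removed at the end without acid or base.

**9 to 7 to 6.** The enol O–Si bond of 9 is cut to the methyl ketone 7, and the C4–O bond of 7 is cut to the ynone 6.
- The chain-side oxygen of the diene is a methyl ether and not a second silyl ether, for a regiochemical reason. A bis(silyloxy)diene would have to come from the unsymmetrical 1,3-diketone with the same chain. Its mono-silyl enol ether is a mixture of two regioisomers that exchange the silyl group between the oxygens, and the second enolisation would then give two dienes, one of them with a substituted terminus.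
- Conjugate addition to 6 puts the methoxy group on the chain-side carbon only. Kinetic enolisation of 7 then occurs only at the methyl group.

**6 to 3 and 4, and 3 to 1 and 2.** The acyl–alkynyl bond and then the C(sp)–C(sp3) bond are cut. This gives the terminal alkyne 3 with the amide 4, and the homoallylic bromide 1 with the acetylide 2; all of the starting materials are commercial.

## Alternatives that were turned down

**Alternative 1:** carbonylative assembly of a flavone.
- Disconnection: C4a–C4, C4–C3 and O1–C2 are cut, which gives the iodophenol A2, one carbonyl carbon from the gas phase and the arylacetylene A3.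
- Forward key step: under PdCl2(PPh3)2 and a secondary amine, the acylpalladium species formed from A2 is alkynylated by A3, and the phenol oxygen then adds 6-endo to the ynone to give the flavone A1.
- For it: it is highly convergent and short, the palladium chemistry is robust, and the prenyl position is fixed on a stable arene. On step economy it is stronger than the chosen route.
- Against it: A1 has a C2=C3 double bond and no stereocentre, so the (2S) centre must come from an enantioselective conjugate reduction of a 5,7-dioxygenated flavone in the presence of a prenyl olefin. A2 must be made as a single regioisomer from a symmetrical phloroglucinol ether, and the C5 methyl ether must later be cleaved without touching O7 or the prenyl group.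
- Comparison: the chosen strategy sets C2 at the moment the ring is formed, at the flavanone oxidation level, and never has to reduce a flavone.

**Alternative 2:** acylketene closure of ring A on a chiral dihydropyranone.
- Disconnection: C4a–C5 is cut, which gives the dioxinone-substituted dihydropyranone A5.
- Forward key step: heating A5 causes cycloreversion of the dioxinone; the acylketene carbon bonds to C4a, and tautomerisation gives A4, which is the same compound as 20.
- For it: the closure is thermal and free of base, so C2 is not at risk in that step. On this point it is stronger than the chosen Claisen closure. It also shares the advantage that ring C exists before ring A, so the prenyl group can only be at C8.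
- Against it: the ketene has to be captured by the weakly nucleophilic α-carbon of a vinylogous ester in competition with dimerisation and O-capture. More seriously, A5 requires a dioxinone on C8, which means either γ-carbanion chemistry on the dihydropyranone (the position a strong base does not deprotonate first) or a much more elaborate diene.
- Comparison: the chosen route reaches the same compound from a commercial three-carbon acid chloride through a C4a–metal species that needs no enolate.

**Alternative 3:** Friedel–Crafts closure of ring C.
- Disconnection: C4–C4a is cut, which gives the (S)-3-aryl-3-aryloxypropanoic acid A7.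
- Forward key step: A7 is activated as a mixed trifluoroacetic anhydride and acylates the one free position ortho to the ether oxygen, giving A6.
- For it: ring A is a stable, electron-rich arene, the acylation can only occur at C4a, and few steps follow. In robustness of the ring-forming step it is at least equal to the chosen route.
- Against it: the stereocentre of A7 is a benzylic aryl ether that must first be made by an invertive etherification of a hindered phenol, and it then has to survive strongly acidic, ionising conditions that also threaten the prenyl olefin. The 2-prenylated phenol must be obtained as one regioisomer. A6 still needs selective cleavage of the C5 methyl ether and removal of the acetates.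
- Comparison: the chosen strategy has neither an ionisable benzylic ether before ring closure nor a regiochemical question for the prenyl group.

Key step: step 6

Assumption: (S)-BINOL is taken to direct the diene to the Si face of the aryl aldehyde, as in related titanium–BINOL allylations and aldol additions; if the opposite sense is found, (R)-BINOL is used.

Remark: 7, 8, 9 and 12 are drawn as (E)-enol ethers; this geometry is lost in step 6 and has no consequence.

## Route

Step 1
Reactants: 1 5-bromo-2-methylpent-2-ene; 2 lithium acetylide–ethylenediamine complex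
Product: 3 6-methylhept-5-en-1-yne
Conditions: DMSO, 15 °C → rt
Reagents that add atoms: none
Why: SN2 alkylation of the acetylide at the primary homoallylic bromide in a dipolar aprotic solvent should give the terminal alkyne; the trisubstituted olefin is inert.

Step 2
Reactants: 3 6-methylhept-5-en-1-yne; 4 N-methoxy-N-methylacetamide
Product: 6 8-methylnon-7-en-3-yn-2-one, via lithium acetylide 5 (not isolated)
Conditions: n-BuLi, THF, −78 °C; 4, −78 → 0 °C; cold 1 M aq. HCl
Reagents that add atoms: none
Why: Acylation of a lithium acetylide with a Weinreb amide stops at the ketone because the tetrahedral adduct is stable until work-up; the acidic quench keeps the liberated amine from adding to the ynone.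

Step 3
Reactants: 6 8-methylnon-7-en-3-yn-2-one
Product: 7 (3E)-4-methoxy-8-methylnona-3,7-dien-2-one
Conditions: MeOH, NaOMe (5 mol%), 0 °C → rt
Reagents that add atoms: methanol, CO
Why: Base-catalysed oxa-Michael addition to the ynone places the methoxy group only on the β-carbon (the future C8a), which fixes the regiochemistry of the vinylogous ester; both enol ether geometries are usable.

Step 4
Reactants: 7 (3E)-4-methoxy-8-methylnona-3,7-dien-2-one
Product: 9 (3E)-4-methoxy-8-methyl-2-(trimethylsilyloxy)nona-1,3,7-triene, via lithium enolate 8 (not isolated)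
Conditions: LiN(iPr)2, THF, −78 °C; Me3SiCl, −78 °C → rt
Reagents that add atoms: chlorotrimethylsilane, C[Si](C)(C)Cl
Why: Kinetic deprotonation of a β-alkoxy enone by a lithium amide takes place at the α′-methyl group and not at the γ-methylene; O-silylation of the enolate then gives the 1-methoxy-3-silyloxy diene with an unsubstituted terminus.

Step 5
Reactants: 10 3,4-dihydroxybenzaldehyde
Product: 11 3,4-bis(tert-butyldimethylsilyloxy)benzaldehyde
Conditions: tBuMe2SiCl, imidazole, DMF, rt
Reagents that add atoms: tert-butyl(chloro)dimethylsilane, CC(C)(C)[Si](C)(C)Cl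
Why: Standard silylation of both phenols; the aldehyde is untouched.

Step 6
Reactants: 9 (3E)-4-methoxy-8-methyl-2-(trimethylsilyloxy)nona-1,3,7-triene; 11 3,4-bis(tert-butyldimethylsilyloxy)benzaldehyde
Product: 13 (2S)-2-[3,4-bis(tert-butyldimethylsilyloxy)phenyl]-6-(4-methylpent-3-en-1-yl)-2,3-dihydro-4H-pyran-4-one, via silylated aldol adduct 12 (not isolated)
Conditions: Ti(OiPr)4 (10 mol%), (S)-BINOL (20 mol%), 4 Å MS, Et2O, −20 °C; then CF3CO2H, CH2Cl2, 0 °C
Reagents that add atoms: none
Why: The chiral binaphtholate complex of tetravalent titanium binds the aldehyde 11, and the unsubstituted terminus of 9, the only nucleophilic carbon of the 2-silyloxy diene, adds in a Mukaiyama aldol manner to form C2–C3; silyl transfer gives 12. Acid then lets the C2 oxygen add to C8a of the β-methoxy enone (6-endo-trig oxa-Michael addition) and methanol is lost, which forms O1–C8a and closes ring C as the vinylogous ester. The closest known reaction type is the titanium–BINOL catalysed cyclocondensation of aryl aldehydes with 1-methoxy-3-silyloxy dienes to 2-aryl-2,3-dihydropyran-4-ones. C2 is the only new stereocentre and is set by the ligand, which shields one face of the coordinated formyl group; the (S)-ligand is expected to give Si-face attack and hence (2S). Regioselectivity needs no further control, because the trisubstituted methoxy-bearing end of the diene is not nucleophilic at carbon and serves only as the acceptor in the ring closure. The bulky, poorly coordinating silyl ethers of 11 keep the catechol oxygens off the titanium centre, and the isolated prenyl olefin is inert to the weak Lewis acid and to brief contact with cold acid.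

Step 7
Reactants: 13 (2S)-2-[3,4-bis(tert-butyldimethylsilyloxy)phenyl]-6-(4-methylpent-3-en-1-yl)-2,3-dihydro-4H-pyran-4-one
Product: 14 (2S)-2-[3,4-bis(tert-butyldimethylsilyloxy)phenyl]-5-iodo-6-(4-methylpent-3-en-1-yl)-2,3-dihydro-4H-pyran-4-one
Conditions: I2, pyridine, CH2Cl2, 0 °C → rt
Reagents that add atoms: iodine, II
Why: C5 of the dihydropyranone (C4a of the flavanone) is the nucleophilic α-carbon of a vinylogous ester and its only vinylic CH, so electrophilic iodination followed by loss of the proton to pyridine gives the α-iodo enone; pyridine-buffered iodine does not add irreversibly to the prenyl olefin, and no enolate is formed, so C2 is safe.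

Step 8
Reactants: 14 (2S)-2-[3,4-bis(tert-butyldimethylsilyloxy)phenyl]-5-iodo-6-(4-methylpent-3-en-1-yl)-2,3-dihydro-4H-pyran-4-one; 15 methyl 3-chloro-3-oxopropanoate
Product: 18 methyl 3-[(2S)-2-[3,4-bis(tert-butyldimethylsilyloxy)phenyl]-6-(4-methylpent-3-en-1-yl)-4-oxo-3,4-dihydro-2H-pyran-5-yl]-3-oxopropanoate, via alkenylmagnesium chloride 16 (not isolated), via alkenylzinc chloride 17 (not isolated)
Conditions: iPrMgCl·LiCl, THF, −40 °C; ZnCl2, −40 °C; then 15, Pd(PPh3)4 (5 mol%), −20 → 0 °C
Reagents that add atoms: none
Why: Iodine–magnesium exchange of a β-alkoxy α-iodo enone is faster at −40 °C than deprotonation at C3 or addition to the deactivated C4 carbonyl; transmetalation gives a non-basic alkenylzinc species that couples with the acid chloride 15 in a Negishi acylation (zerovalent palladium) without removing its acidic methylene protons. C2 is not involved.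

Step 9
Reactants: 18 methyl 3-[(2S)-2-[3,4-bis(tert-butyldimethylsilyloxy)phenyl]-6-(4-methylpent-3-en-1-yl)-4-oxo-3,4-dihydro-2H-pyran-5-yl]-3-oxopropanoate
Product: 20 (2S)-2-[3,4-bis(tert-butyldimethylsilyloxy)phenyl]-5,7-dihydroxy-8-(3-methylbut-2-en-1-yl)-2,3-dihydro-4H-chromen-4-one, via chromane-4,5,7-trione tautomer 19 (not isolated)
Conditions: LiN(SiMe3)2 (1.0 equiv), THF, −78 → 50 °C; cold 1 M aq. HCl
Reagents that add atoms: none
Why: One equivalent of base gives the monoanion of the tricarbonyl system; its tautomer with the charge on C8 (vinylogous to C4=O and C5=O through C4a=C8a) attacks the ester carbonyl C7 in a 6-exo-trig Claisen (Dieckmann-type) condensation, methoxide leaves, and enolisation of 19 gives the aromatic ring A with the prenyl group necessarily at C8. The C3 protons are far less acidic than those at C6 and C8, so the enolate that could expel O1 is not formed and C2 is retained.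

Step 10
Reactants: 20 (2S)-2-[3,4-bis(tert-butyldimethylsilyloxy)phenyl]-5,7-dihydroxy-8-(3-methylbut-2-en-1-yl)-2,3-dihydro-4H-chromen-4-one
Product: 21 (2S)-2-[3,4-bis(tert-butyldimethylsilyloxy)phenyl]-5-hydroxy-7-methoxy-8-(3-methylbut-2-en-1-yl)-2,3-dihydro-4H-chromen-4-one
Conditions: MeOH, PPh3, iPrO2C–N=N–CO2iPr (DIAD), THF, 0 °C → rt
Reagents that add atoms: methanol, CO
Why: The 5-OH is held in a hydrogen bond to C4=O, so the free and more acidic 7-OH is the phenol alkylated in the Mitsunobu reaction; the neutral medium does not enolise C3 and leaves the aryl silyl ethers intact.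

Step 11
Reactants: 21 (2S)-2-[3,4-bis(tert-butyldimethylsilyloxy)phenyl]-5-hydroxy-7-methoxy-8-(3-methylbut-2-en-1-yl)-2,3-dihydro-4H-chromen-4-one
Product: 22 (2S)-2-(3,4-dihydroxyphenyl)-5-hydroxy-7-methoxy-8-(3-methylbut-2-en-1-yl)-2,3-dihydro-4H-chromen-4-one
Conditions: Bu4NF, AcOH (1:1), THF, 0 °C
Reagents that add atoms: none
Why: Fluoride cleaves both aryl silyl ethers; buffering with acetic acid keeps the liberated catechol protonated, so no phenoxide-driven opening of ring C can racemise C2, and the prenyl group is not exposed to strong acid.

## Compound list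

1 | 5-bromo-2-methylpent-2-ene | CC(C)=CCCBr | starting material
2 | lithium acetylide–ethylenediamine complex | [Li+].[C-]#C.NCCN | starting material
3 | 6-methylhept-5-en-1-yne | C#CCCC=C(C)C | intermediate
4 | N-methoxy-N-methylacetamide | CC(=O)N(C)OC | starting material
5 | lithium 6-methylhept-5-en-1-yn-1-ide | [Li]C#CCCC=C(C)C | intermediate
6 | 8-methylnon-7-en-3-yn-2-one | CC(=O)C#CCCC=C(C)C | intermediate
7 | (3E)-4-methoxy-8-methylnona-3,7-dien-2-one | CC(=O)/C=C(/OC)CCC=C(C)C | intermediate
8 | lithium (3E)-4-methoxy-8-methylnona-1,3,7-trien-2-olate | [Li]OC(=C)/C=C(/OC)CCC=C(C)C | intermediate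
9 | (3E)-4-methoxy-8-methyl-2-(trimethylsilyloxy)nona-1,3,7-triene | C=C(O[Si](C)(C)C)/C=C(/OC)CCC=C(C)C | intermediate
10 | 3,4-dihydroxybenzaldehyde | O=Cc1ccc(O)c(O)c1 | starting material
11 | 3,4-bis(tert-butyldimethylsilyloxy)benzaldehyde | O=Cc1ccc(O[Si](C)(C)C(C)(C)C)c(O[Si](C)(C)C(C)(C)C)c1 | intermediate
12 | (1S,4E)-1-[3,4-bis(tert-butyldimethylsilyloxy)phenyl]-5-methoxy-9-methyl-1-(trimethylsilyloxy)deca-4,8-dien-3-one | CC(C)=CCC/C(OC)=C\C(=O)C[C@@H](c1ccc(O[Si](C)(C)C(C)(C)C)c(O[Si](C)(C)C(C)(C)C)c1)O[Si](C)(C)C | intermediate
13 | (2S)-2-[3,4-bis(tert-butyldimethylsilyloxy)phenyl]-6-(4-methylpent-3-en-1-yl)-2,3-dihydro-4H-pyran-4-one | CC(C)=CCCC1=CC(=O)C[C@@H](c2ccc(O[Si](C)(C)C(C)(C)C)c(O[Si](C)(C)C(C)(C)C)c2)O1 | intermediate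
14 | (2S)-2-[3,4-bis(tert-butyldimethylsilyloxy)phenyl]-5-iodo-6-(4-methylpent-3-en-1-yl)-2,3-dihydro-4H-pyran-4-one | CC(C)=CCCC1=C(I)C(=O)C[C@@H](c2ccc(O[Si](C)(C)C(C)(C)C)c(O[Si](C)(C)C(C)(C)C)c2)O1 | intermediate
15 | methyl 3-chloro-3-oxopropanoate (methyl malonyl chloride) | COC(=O)CC(Cl)=O | starting material
16 | chloro[(2S)-2-[3,4-bis(tert-butyldimethylsilyloxy)phenyl]-6-(4-methylpent-3-en-1-yl)-4-oxo-3,4-dihydro-2H-pyran-5-yl]magnesium | CC(C)=CCCC1=C([Mg]Cl)C(=O)C[C@@H](c2ccc(O[Si](C)(C)C(C)(C)C)c(O[Si](C)(C)C(C)(C)C)c2)O1 | intermediate
17 | chloro[(2S)-2-[3,4-bis(tert-butyldimethylsilyloxy)phenyl]-6-(4-methylpent-3-en-1-yl)-4-oxo-3,4-dihydro-2H-pyran-5-yl]zinc | CC(C)=CCCC1=C([Zn]Cl)C(=O)C[C@@H](c2ccc(O[Si](C)(C)C(C)(C)C)c(O[Si](C)(C)C(C)(C)C)c2)O1 | intermediate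
18 | methyl 3-[(2S)-2-[3,4-bis(tert-butyldimethylsilyloxy)phenyl]-6-(4-methylpent-3-en-1-yl)-4-oxo-3,4-dihydro-2H-pyran-5-yl]-3-oxopropanoate | COC(=O)CC(=O)C1=C(CCC=C(C)C)O[C@H](c2ccc(O[Si](C)(C)C(C)(C)C)c(O[Si](C)(C)C(C)(C)C)c2)CC1=O | intermediate
19 | (2S)-2-[3,4-bis(tert-butyldimethylsilyloxy)phenyl]-8-(3-methylbut-2-en-1-yl)-2,3-dihydro-4H-chromene-4,5,7(6H,8H)-trione | O=C1CC(=O)C2=C(O[C@H](c3ccc(O[Si](C)(C)C(C)(C)C)c(O[Si](C)(C)C(C)(C)C)c3)CC2=O)C1CC=C(C)C | intermediate
20 | (2S)-2-[3,4-bis(tert-butyldimethylsilyloxy)phenyl]-5,7-dihydroxy-8-(3-methylbut-2-en-1-yl)-2,3-dihydro-4H-chromen-4-one | Oc1cc(O)c2c(c1CC=C(C)C)O[C@H](c1ccc(O[Si](C)(C)C(C)(C)C)c(O[Si](C)(C)C(C)(C)C)c1)CC2=O | intermediate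
21 | (2S)-2-[3,4-bis(tert-butyldimethylsilyloxy)phenyl]-5-hydroxy-7-methoxy-8-(3-methylbut-2-en-1-yl)-2,3-dihydro-4H-chromen-4-one | COc1cc(O)c2c(c1CC=C(C)C)O[C@H](c1ccc(O[Si](C)(C)C(C)(C)C)c(O[Si](C)(C)C(C)(C)C)c1)CC2=O | intermediate
22 | (2S)-2-(3,4-dihydroxyphenyl)-5-hydroxy-7-methoxy-8-(3-methylbut-2-en-1-yl)-2,3-dihydro-4H-chromen-4-one | COc1cc(O)c2c(c1CC=C(C)C)O[C@H](c1ccc(O)c(O)c1)CC2=O | target

## Step count and least certain steps

Total step count: 11. Longest linear sequence: 10 steps (steps 1–4 and 6–11); step 5 is the one-step branch.

**Step 6 (key step).**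
- What may go wrong: poor facial selectivity, because an achiral silyl-cation-catalysed background aldol can compete with the titanium cycle for this electron-rich trisubstituted diene. In the acid stage, hydrolysis of the enol ether to the open 1,3-diketone may win over ring closure, or the prenyl olefin may be protonated.
- Fallback: set out from 7 and 11. The methyl ketone 7 is converted into its diisopinocampheylboron enolate (Ipc2BCl, Et3N, Et2O, −78 °C; the enantiomer of the reagent is chosen to deliver the (S)-carbinol) and added to 11. Oxidative work-up gives (1S,4E)-1-[3,4-bis(tert-butyldimethylsilyloxy)phenyl]-1-hydroxy-5-methoxy-9-methyldeca-4,8-dien-3-one F1. Brief treatment with CF3CO2H in CH2Cl2 then closes it by oxa-Michael addition and loss of methanol. The fallback comes back to the route at 13.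

**Step 8.**
- What may go wrong: the exchange reagent may deprotonate C3 or add to C4=O instead of exchanging. The C5–metal bond is anti to the ring C–O bond at C6, so β-elimination to a ring-opened ynone is possible on warming. The organometallic may also be quenched by the acidic methylene of 15 or of 18.
- Fallback: set out from 14 and avoid polar organometallics. Stannylation (Me3SnSnMe3, Pd(PPh3)4, toluene, 80 °C) gives (2S)-2-[3,4-bis(tert-butyldimethylsilyloxy)phenyl]-6-(4-methylpent-3-en-1-yl)-5-(trimethylstannyl)-2,3-dihydro-4H-pyran-4-one F2. A Stille acylation with 15 (PdCl2(PPh3)2, THF, 50 °C) then returns to the route at 18.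

**Step 9.**
- What may go wrong: slow ring closure, because in the monoanion the charge sits mainly on C6 (between ketone and ester) and the reactive C8 carbanion is the minor tautomer. If the reaction is forced, the liberated methoxide may cleave the aryl silyl ethers, the enolate oxygen may attack C8a and open ring C by addition–elimination to a 4-pyranone, or excess base may deprotonate C3 and cause retro-oxa-Michael loss of C2.
- Fallback: set out from 14 and build the ring in the other order.
  - Methoxycarbonylation (Pd(OAc)2, dppf, CO, MeOH, Et3N, DMF, 60 °C) gives methyl (2S)-2-[3,4-bis(tert-butyldimethylsilyloxy)phenyl]-6-(4-methylpent-3-en-1-yl)-4-oxo-3,4-dihydro-2H-pyran-5-carboxylate F3.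
  - In F3 the C8 protons are activated by ketone and ester together and are removed selectively (LiN(SiMe3)2, THF, −78 °C); acylation of this anion with 4 gives methyl (2S)-2-[3,4-bis(tert-butyldimethylsilyloxy)phenyl]-6-(6-methyl-2-oxohept-5-en-3-yl)-4-oxo-3,4-dihydro-2H-pyran-5-carboxylate F4.
  - Further base (NaH, THF) closes the acetyl methyl group onto the ester, in the way 2-acetonylbenzoates give naphthalene-1,3-diols. Loss of methanol and enolisation bring the route back at 20.

## Further compounds

F1 | step 6 | (1S,4E)-1-[3,4-bis(tert-butyldimethylsilyloxy)phenyl]-1-hydroxy-5-methoxy-9-methyldeca-4,8-dien-3-one | CC(C)=CCC/C(OC)=C\C(=O)C[C@H](O)c1ccc(O[Si](C)(C)C(C)(C)C)c(O[Si](C)(C)C(C)(C)C)c1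
F2 | step 8 | (2S)-2-[3,4-bis(tert-butyldimethylsilyloxy)phenyl]-6-(4-methylpent-3-en-1-yl)-5-(trimethylstannyl)-2,3-dihydro-4H-pyran-4-one | CC(C)=CCCC1=C([Sn](C)(C)C)C(=O)C[C@@H](c2ccc(O[Si](C)(C)C(C)(C)C)c(O[Si](C)(C)C(C)(C)C)c2)O1
F3 | step 9 | methyl (2S)-2-[3,4-bis(tert-butyldimethylsilyloxy)phenyl]-6-(4-methylpent-3-en-1-yl)-4-oxo-3,4-dihydro-2H-pyran-5-carboxylate | COC(=O)C1=C(CCC=C(C)C)O[C@H](c2ccc(O[Si](C)(C)C(C)(C)C)c(O[Si](C)(C)C(C)(C)C)c2)CC1=O
F4 | step 9 | methyl (2S)-2-[3,4-bis(tert-butyldimethylsilyloxy)phenyl]-6-(6-methyl-2-oxohept-5-en-3-yl)-4-oxo-3,4-dihydro-2H-pyran-5-carboxylate | COC(=O)C1=C(C(CC=C(C)C)C(C)=O)O[C@H](c2ccc(O[Si](C)(C)C(C)(C)C)c(O[Si](C)(C)C(C)(C)C)c2)CC1=O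
A1 | alternative 1 | 2-[3,4-bis(methoxymethoxy)phenyl]-5,7-dimethoxy-8-(3-methylbut-2-en-1-yl)-4H-chromen-4-one | COc1cc(OC)c2c(c1CC=C(C)C)OC(c1ccc(OCOC)c(OCOC)c1)=CC2=O
A2 | alternative 1 | 2-iodo-3,5-dimethoxy-6-(3-methylbut-2-en-1-yl)phenol | COc1cc(OC)c(I)c(O)c1CC=C(C)C
A3 | alternative 1 | 4-ethynyl-1,2-bis(methoxymethoxy)benzene | C#Cc1ccc(OCOC)c(OCOC)c1
A4 | alternative 2 | (2S)-2-[3,4-bis(tert-butyldimethylsilyloxy)phenyl]-5,7-dihydroxy-8-(3-methylbut-2-en-1-yl)-2,3-dihydro-4H-chromen-4-one | Oc1cc(O)c2c(c1CC=C(C)C)O[C@H](c1ccc(O[Si](C)(C)C(C)(C)C)c(O[Si](C)(C)C(C)(C)C)c1)CC2=O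
A5 | alternative 2 | (2S)-2-[3,4-bis(tert-butyldimethylsilyloxy)phenyl]-6-[1-(2,2-dimethyl-4-oxo-4H-1,3-dioxin-6-yl)-4-methylpent-3-en-1-yl]-2,3-dihydro-4H-pyran-4-one | CC(C)=CCC(C1=CC(=O)OC(C)(C)O1)C1=CC(=O)C[C@@H](c2ccc(O[Si](C)(C)C(C)(C)C)c(O[Si](C)(C)C(C)(C)C)c2)O1
A6 | alternative 3 | (2S)-2-(3,4-diacetoxyphenyl)-5,7-dimethoxy-8-(3-methylbut-2-en-1-yl)-2,3-dihydro-4H-chromen-4-one | COc1cc(OC)c2c(c1CC=C(C)C)O[C@H](c1ccc(OC(C)=O)c(OC(C)=O)c1)CC2=O
A7 | alternative 3 | (3S)-3-(3,4-diacetoxyphenyl)-3-[3,5-dimethoxy-2-(3-methylbut-2-en-1-yl)phenoxy]propanoic acid | COc1cc(OC)c(CC=C(C)C)c(O[C@@H](CC(=O)O)c2ccc(OC(C)=O)c(OC(C)=O)c2)c1
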